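**The problem**

Target 12 is a benzophenone whose ketone carbon C7 joins two benzene rings that are each substituted at both ortho positions. Ring A carries C1 on C7, OH at C2, Cl at C3, OMe at C4, H at C5 and OMe at C6; ring B carries C1' on C7, OMe at C2', OH at C4' and CH3 at C6'. The rings share no bond other than those to C7, so a synthesis must either join two hindered aryl partners at the ketone or make the ketone first and grow one ring onto it. There is no stereocenter in 12, so every question is one of position. Three oxygens on ring A must end as one free hydroxyl and two methyl ethers, chlorine must sit at C3 and not at the similarly activated C5, and ring B must keep one free and one methylated oxygen. Both rings are electron-rich, so an electrophilic chlorination has to choose ring A over ring B. The aryl C–Cl bond will not survive reductive conditions, the methoxyls ortho to the ketone are open to chelation-assisted cleavage by strong Lewis acids, and the β-hydroxy and β-keto pyranones met on the way eliminate or cleave under careless base treatment. The enabling feature is that ring A is an acylphloroglucinol: with C1 on C7 and oxygen on C2, C4 and C6, the chain C7–C1–C6–C5–C4–C3–C2 is a 3,5,7-trioxoheptanoate with C2 as the carboxyl carbon, so the ring can be closed by a Claisen condensation between C1 and C2. Pyranone 4 carries this chain in masked form, with the C4 oxygen already methylated and the carboxyl activated as a lactone.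

**Retrosynthesis**

Target 12 is traced back to its 4'-benzyl ether 11 by cutting only the O–CH2Ph bond. A benzyl ether is preferred over silyl, acetal or ester protection because it must survive an amide base, refluxing alkoxide, two alkylations and an electrophilic chlorination. Its removal is asked to spare the aryl chloride and the methoxyls next to the ketone, which points to a Lewis-acid cleavage at low temperature and away from hydrogenolysis.

Chloride 11 is traced to phenol 10 by cutting the C3–Cl bond. The cut is placed here because 10 has a single free hydroxyl, at C2 of ring A, and C3 is its only ortho position, while ring B has no free hydroxyl at all. Chlorinating earlier, at diol 9 or on pyranone 4, would fix C3 by symmetry or by the skeleton but would then leave two unlike hydroxyls to be told apart in the methylation. The forward step must place one chlorine ortho to the hydroxyl, on ring A only.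

Phenol 10 is traced to diol 9 by cutting the O–CH3 bond at C6. Ring A of 9 has a mirror plane through C1 and C4, so its two hydroxyls are equivalent and the first methylation can give only one product. The forward reaction has only to stop after one methyl group, which the hydrogen bond of the remaining hydroxyl to the ketone should ensure.

Diol 9 is traced to pyranone ketone 7 by cutting the C1–C2 bond of ring A; this is the key disconnection and passes through the open-chain ester 8. The neighbouring cuts at C1–C7 or C7–C1' would require acylating an arene with a di-ortho-substituted benzoyl unit and would face an ortho/para choice on a phloroglucinol ether. The chosen cut replaces a hexasubstituted benzene by a monosubstituted heterocycle in which the C4 methoxyl is already present. The forward step must favour Claisen closure by the carbon between the two ketones over aldol closure, O-cyclization and cleavage of the diketone.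

Ketone 7 is traced to carbinol 6 by a change of oxidation level, and 6 to aldehyde 3 and pyranone 4 by cutting the bond between the carbinol carbon (the future C7) and the methylene carbon (the future C1). Addition to an aldehyde is chosen over acylation by the corresponding ester because a 2,6-disubstituted benzoate is a poor acyl donor, whereas the aldehyde accepts a carbanion readily. The forward steps require deprotonation of 4 at its 6-methyl group, 1,2-addition without elimination, and a mild oxidation.

Aldehyde 3 is traced through phenol 2 to the commercial dihydroxy aldehyde 1 by cutting two O–C bonds. In 1 the carbon framework of ring B, including the C6' methyl and the future C7, is complete. The two hydroxyls are distinguished by the hydrogen bond of the ortho hydroxyl to the formyl group, so the para hydroxyl is benzylated first and the ortho hydroxyl methylated second.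

**Roads not taken**

Alternative 1: Ring B would be made last by cutting its C1'–C2' and C5'–C6' bonds.
- Forward step: the ring A ynone A1, 1-[3-chloro-4,6-dimethoxy-2-(methoxymethoxy)phenyl]but-2-yn-1-one, is heated with the trioxygenated diene A2, 1,1-dimethoxy-3-(trimethylsilyloxy)buta-1,3-diene. The [4+2] adduct aromatizes by loss of one alkoxy group and is desilylated to A3, the 2-O-methoxymethyl ether of 12, one acid step from the target.
- Merits: the polarities match, since the CH2 terminus of A2 attacks the methyl-bearing β-carbon of A1. Ring B arrives with methyl, methoxyl and free hydroxyl in place, and the chlorine is fixed before the rings are joined.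
- Weak points: A1 is an internal ynone with a β-methyl group and a carbonyl twisted out of conjugation with its di-ortho-substituted ring, so it is a sluggish dienophile, while A2 is fragile to heat and moisture. Open-chain Michael-type adducts may fail to cyclize. All positional problems of ring A (chlorine site, three distinct oxygens, site of the acyl carbon) move into the preparation of A1, where they must be solved by electrophilic substitutions with ortho/para choices.
- Comparison: the length is about the same as the chosen plan. Alternative 1 is better in that the chlorine position is never in doubt at a late stage and no chlorination has to select between two electron-rich rings. The chosen plan sets against this that the chain defines the oxygen pattern of ring A, that diol 9 is symmetric, and that its key step has a close precedent.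

Alternative 2: Both bonds to C7 would be cut.
- Forward step: the ring A iodide A4, 2-chloro-4-iodo-1,5-dimethoxy-3-(methoxymethoxy)benzene, carbon monoxide A5 and the ring B boronic acid A6, [2-methoxy-4-(methoxymethoxy)-6-methylphenyl]boronic acid, are combined in a carbonylative Suzuki coupling under a palladium catalyst with a bulky electron-rich alkylphosphine and a carbonate base. The product is the bis(methoxymethyl) ether A7, which one acid treatment converts into 12.
- Merits: this is the most convergent plan, with the shortest longest linear sequence, both protecting groups removed together, and no redox adjustment.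
- Weak points: A4 and A6 are both di-ortho-substituted. Transmetalation of a 2,6-disubstituted electron-rich boronic acid to a hindered acyl-palladium species is slow, and protodeboronation of A6 and direct biaryl coupling without A5 compete. A phosphine of the kind needed also activates aryl chlorides, so the C3–Cl bond of A4 and A7 is at risk. A4 and A6 each need several regiocontrolled steps.
- Comparison: Alternative 2 is shorter in its longest sequence and more modular than the chosen plan, and that advantage is real. The chosen plan sets against it that the hindered ketone is made by carbanion addition to an aldehyde, which is little affected by ortho substituents, and that all oxygen differentiation comes from chelation and symmetry without separate protecting-group work on two arenes.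

Alternative 3: The C7–C1' bond and the bond from C6' to the future methyl carbon would be cut.
- Forward step: fluoride releases an aryne from the silyl triflate A8, 5-(benzyloxy)-3-methoxy-2-(trimethylsilyl)phenyl trifluoromethanesulfonate. The aryne inserts into the CH2–C(=O) bond of the ring A β-ketoester A9, methyl 3-[2-(benzyloxy)-3-chloro-4,6-dimethoxyphenyl]-3-oxopropanoate, giving the arylacetate A10.
- Merits: the conditions are mild, and the hindered aryl–carbonyl bond is made by an intramolecular acyl shift through a four-membered alkoxide. The regiochemistry is set by the aryne methoxyl, because the enolate adds at the aryne carbon remote from it and the acyl group ends up next to it, as required.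
- Weak points: the ketone of A9 lies between two ortho substituents, so closure to the four-membered alkoxide may lose to simple protonation, which gives α-arylation only. A8 and A9 each need a multi-step, regiocontrolled preparation. The C6' substituent arrives as CH2CO2Me and must be cut down to CH3 by hydrolysis and a forcing decarboxylation, and two benzyl ethers must then be removed beside the aryl chloride.
- Comparison: this route is clearly longer than the chosen plan. It is better in one respect: the tetra-ortho-substituted ketone and the ring B carbon substituent form in a single redox-neutral step with no late chlorination. The chosen plan sets against this that the C6' methyl comes with aldehyde 1, that both building blocks are commercial, and that the sequence is about half as long.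

Key step: step 5

Assumption: 12 has no stereocenter; the only one met on the way, the carbinol carbon of 6, is formed racemic and is erased by the oxidation in step 4.

Step 1
Reactants: 1 2,4-dihydroxy-6-methylbenzaldehyde
Product: 2 4-(benzyloxy)-2-hydroxy-6-methylbenzaldehyde
Conditions: BnBr (1.05 equiv), K2CO3 (1.0 equiv), acetone, rt
Reagents that add atoms: benzyl bromide, BrCc1ccccc1
Why: Williamson ether synthesis; the 2-hydroxyl is held in a hydrogen bond to the formyl group and is the less acidic one, so with one equivalent of mild base the 4-hydroxyl para to the aldehyde should be alkylated first.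

Step 2
Reactants: 2 4-(benzyloxy)-2-hydroxy-6-methylbenzaldehyde
Product: 3 4-(benzyloxy)-2-methoxy-6-methylbenzaldehyde
Conditions: MeI, K2CO3, DMF, 40 °C
Reagents that add atoms: iodomethane, CI
Why: Williamson O-methylation of the remaining chelated phenol, which needs the polar solvent and gentle warming; no other nucleophilic site is left in 2.

Step 3
Reactants: 3 4-(benzyloxy)-2-methoxy-6-methylbenzaldehyde; 4 4-methoxy-6-methyl-2H-pyran-2-one
Product: 6 rac-6-{2-[4-(benzyloxy)-2-methoxy-6-methylphenyl]-2-hydroxyethyl}-4-methoxy-2H-pyran-2-one, via lithiated pyranone 5 (not isolated)
Conditions: 4, LiN(iPr)2 (1.1 equiv), THF, −78 °C; then 3, −78 °C; AcOH quench at −78 °C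
Reagents that add atoms: none
Why: Kinetic deprotonation of 4 by the hindered amide base takes place at the 6-methyl group (the vinylogous γ-position), and the resulting dienolate 5 adds to the non-enolizable aldehyde 3 in an aldol-type addition; the cold acidic quench should prevent retro-aldol cleavage and dehydration, and the new carbinol center is racemic and is removed in step 4.

Step 4
Reactants: 6 rac-6-{2-[4-(benzyloxy)-2-methoxy-6-methylphenyl]-2-hydroxyethyl}-4-methoxy-2H-pyran-2-one
Product: 7 6-{2-[4-(benzyloxy)-2-methoxy-6-methylphenyl]-2-oxoethyl}-4-methoxy-2H-pyran-2-one
Conditions: Dess–Martin periodinane (1.2 equiv), CH2Cl2, 0 °C to rt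
Reagents that add atoms: none
Why: Dess–Martin oxidation of a hindered secondary benzylic alcohol under nearly neutral conditions; no base is present that could eliminate water to a styrylpyranone, and the benzyl ether, enol ether and lactone are inert to the reagent.

Step 5
Reactants: 7 6-{2-[4-(benzyloxy)-2-methoxy-6-methylphenyl]-2-oxoethyl}-4-methoxy-2H-pyran-2-one
Product: 9 [4-(benzyloxy)-2-methoxy-6-methylphenyl](2,6-dihydroxy-4-methoxyphenyl)methanone, via ring-opened enol-ether diketo ester 8 (not isolated)
Conditions: Mg(OMe)2 (5 equiv), MeOH, reflux; then 1 M HCl, 0 °C
Reagents that add atoms: none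
Why: Mg(OMe)2 removes the acidic methylene proton of 7 and methoxide adds to the lactone carbonyl, opening the pyranone to the magnesium-chelated β-diketonate of ester 8, whose (E)-enol ether, inherited from the ring, keeps the ester carbon cis to the chain and within reach of the carbon between the two ketones. That carbon attacks the ester carbonyl in a Claisen (Dieckmann-type) condensation, a 6-exo-trig closure that forms the C1–C2 bond of ring A; loss of methoxide gives a 2-aroyl-5-methoxycyclohexenedione that enolizes at once to the aromatic ring, which makes the sequence irreversible. The closest known reaction type is the biomimetic Claisen cyclization of 3,5,7-triketo esters and of 6-(2-oxoalkyl)-4-oxygenated 2-pyranones to acylphloroglucinols under Mg(OMe)2. No stereocenter is formed. The step needs C-acylation by the central carbon in preference to aldol closure onto the aryl ketone, to O-cyclization onto the enol-ether carbon (a 4-pyranone) and to methanolysis of the diketone. Aldol closure is disfavoured because the ester α-carbon is an enol-ether CH that becomes nucleophilic only after a second deprotonation and because its acceptor, the aryl ketone, is shielded by the ortho methoxyl and methyl of ring B. Magnesium chelation ties up both ketone oxygens, leaves carbon as the nucleophilic site and protects the diketone from cleavage. The C4 methoxyl passes through unchanged, so 9 should emerge with the para oxygen already methylated and two equivalent hydroxyls.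

Step 6
Reactants: 9 [4-(benzyloxy)-2-methoxy-6-methylphenyl](2,6-dihydroxy-4-methoxyphenyl)methanone
Product: 10 [4-(benzyloxy)-2-methoxy-6-methylphenyl](2-hydroxy-4,6-dimethoxyphenyl)methanone
Conditions: Me2SO4 (1.05 equiv), K2CO3 (1.1 equiv), acetone, reflux
Reagents that add atoms: dimethyl sulfate, COS(=O)(=O)OC
Why: Williamson methylation with one equivalent of electrophile; the two hydroxyls of 9 are equivalent by symmetry, so only one mono-ether can form, and the remaining hydroxyl is then locked in a hydrogen bond to the ketone and reacts much more slowly, as is general for 2,6-dihydroxyaryl ketones.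

Step 7
Reactants: 10 [4-(benzyloxy)-2-methoxy-6-methylphenyl](2-hydroxy-4,6-dimethoxyphenyl)methanone
Product: 11 [4-(benzyloxy)-2-methoxy-6-methylphenyl](3-chloro-2-hydroxy-4,6-dimethoxyphenyl)methanone
Conditions: SO2Cl2 (1.0 equiv), 2,2,6,6-tetramethylpiperidine (5 mol %), toluene, 0 °C to rt
Reagents that add atoms: sulfuryl chloride, O=S(=O)(Cl)Cl
Why: Electrophilic aromatic chlorination of a phenol with SO2Cl2 under secondary-amine catalysis, which delivers chlorine ortho to a free hydroxyl; C3 is the only position ortho to the C2 hydroxyl and is the site that halogenation of chelated 2-hydroxy-4,6-dimethoxyaryl ketones generally prefers, while ring B has no free hydroxyl and only two oxygen donors against three on ring A.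

Step 8
Reactants: 11 [4-(benzyloxy)-2-methoxy-6-methylphenyl](3-chloro-2-hydroxy-4,6-dimethoxyphenyl)methanone
Product: 12 (3-chloro-2-hydroxy-4,6-dimethoxyphenyl)(4-hydroxy-2-methoxy-6-methylphenyl)methanone
Conditions: BCl3 (3 equiv), pentamethylbenzene (3 equiv), CH2Cl2, −78 °C; then MeOH, H2O
Reagents that add atoms: none
Why: Lewis-acid cleavage of an aryl benzyl ether with BCl3, the benzyl cation being trapped by pentamethylbenzene in a Friedel–Crafts alkylation; at −78 °C the methyl ethers, the aryl chloride and the ketone should be retained, and hydrogenolysis, which would endanger the C–Cl bond, is avoided.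

**Compound list**

1 | 2,4-dihydroxy-6-methylbenzaldehyde | Cc1cc(O)cc(O)c1C=O | starting material
2 | 4-(benzyloxy)-2-hydroxy-6-methylbenzaldehyde | Cc1cc(OCc2ccccc2)cc(O)c1C=O | intermediate
3 | 4-(benzyloxy)-2-methoxy-6-methylbenzaldehyde | COc1cc(OCc2ccccc2)cc(C)c1C=O | intermediate
4 | 4-methoxy-6-methyl-2H-pyran-2-one | COc1cc(C)oc(=O)c1 | starting material
5 | [(4-methoxy-2-oxo-2H-pyran-6-yl)methyl]lithium (lithiated pyranone, not isolated) | [Li]Cc1cc(OC)cc(=O)o1 | intermediate
6 | rac-6-{2-[4-(benzyloxy)-2-methoxy-6-methylphenyl]-2-hydroxyethyl}-4-methoxy-2H-pyran-2-one (racemic carbinol) | COc1cc(CC(O)c2c(C)cc(OCc3ccccc3)cc2OC)oc(=O)c1 | intermediate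
7 | 6-{2-[4-(benzyloxy)-2-methoxy-6-methylphenyl]-2-oxoethyl}-4-methoxy-2H-pyran-2-one | COc1cc(CC(=O)c2c(C)cc(OCc3ccccc3)cc2OC)oc(=O)c1 | intermediate
8 | methyl (2E)-7-[4-(benzyloxy)-2-methoxy-6-methylphenyl]-3-methoxy-5,7-dioxohept-2-enoate (present as its magnesium chelate, not isolated) | COC(=O)/C=C(/OC)CC(=O)CC(=O)c1c(C)cc(OCc2ccccc2)cc1OC | intermediate
9 | [4-(benzyloxy)-2-methoxy-6-methylphenyl](2,6-dihydroxy-4-methoxyphenyl)methanone | COc1cc(O)c(C(=O)c2c(C)cc(OCc3ccccc3)cc2OC)c(O)c1 | intermediate
10 | [4-(benzyloxy)-2-methoxy-6-methylphenyl](2-hydroxy-4,6-dimethoxyphenyl)methanone | COc1cc(O)c(C(=O)c2c(C)cc(OCc3ccccc3)cc2OC)c(OC)c1 | intermediate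
11 | [4-(benzyloxy)-2-methoxy-6-methylphenyl](3-chloro-2-hydroxy-4,6-dimethoxyphenyl)methanone | COc1cc(OC)c(C(=O)c2c(C)cc(OCc3ccccc3)cc2OC)c(O)c1Cl | intermediate
12 | (3-chloro-2-hydroxy-4,6-dimethoxyphenyl)(4-hydroxy-2-methoxy-6-methylphenyl)methanone | COc1cc(OC)c(C(=O)c2c(C)cc(O)cc2OC)c(O)c1Cl | target

**Step count and risks**

Total step count: 8. Longest linear sequence: 8 steps, from 1 to 12; pyranone 4 is used as purchased and enters at step 3.

Steps least certain to work:

Step 5 (key step).
- What may go wrong: the ring-opened chelate may be diverted before C-acylation. The carbon between the two ketones carries a hindered aroyl group and may react slowly, which gives time for methanolysis of the diketone (retro-Claisen cleavage) or for O-cyclization onto the enol-ether carbon.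
- Fallback: this abandons ring construction and joins two preformed arenes, setting out from 3 and returning at 10. Commercial 3,5-dimethoxyphenol would be protected with chloromethyl methyl ether and iPr2NEt as 1,3-dimethoxy-5-(methoxymethoxy)benzene F1. Ortho-lithiation of F1 with n-BuLi in THF should occur between the acetal oxygen and a methoxyl, the acetal being the stronger director. Addition of the aryllithium to 3 should give the diaryl carbinol [4-(benzyloxy)-2-methoxy-6-methylphenyl][2,4-dimethoxy-6-(methoxymethoxy)phenyl]methanol F2. Dess–Martin oxidation would give the ketone [4-(benzyloxy)-2-methoxy-6-methylphenyl][2,4-dimethoxy-6-(methoxymethoxy)phenyl]methanone F3, and HCl in methanol would remove the acetal to deliver 10.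

Step 7.
- What may go wrong: loss of site selectivity, by attack para to the hydroxyl at C5 between the two methoxyls, by attack on ring B (whose dialkoxytoluene unit is twisted out of conjugation with the ketone and is itself electron-rich), or by a second chlorination.
- Fallback: the chlorine is bought with the building block; the sequence sets out from 3 and returns at 11. Commercial 2-chloro-3,5-dimethoxyphenol would be converted into its methoxymethyl ether 2-chloro-1,5-dimethoxy-3-(methoxymethoxy)benzene F4. F4 would be lithiated with n-BuLi at the position between the acetal oxygen and the methoxyl (no hydrogen lies ortho to chlorine, so no aryne can form) and added to 3 to give [4-(benzyloxy)-2-methoxy-6-methylphenyl][3-chloro-4,6-dimethoxy-2-(methoxymethoxy)phenyl]methanol F5. Dess–Martin oxidation would give [4-(benzyloxy)-2-methoxy-6-methylphenyl][3-chloro-4,6-dimethoxy-2-(methoxymethoxy)phenyl]methanone F6, and HCl in methanol would give 11.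

Step 3.
- What may go wrong: the addition to the hindered, electron-rich aldehyde may be slow, and the lithium aldolate may revert by retro-aldol cleavage or lose water to a styrylpyranone if it warms before the quench.
- Fallback: acylation replaces addition and oxidation; the sequence sets out from 3 and returns at 7. Pinnick oxidation of 3 (NaClO2, NaH2PO4, 2-methyl-2-butene) would give 4-(benzyloxy)-2-methoxy-6-methylbenzoic acid F7, and oxalyl chloride with catalytic DMF would give 4-(benzyloxy)-2-methoxy-6-methylbenzoyl chloride F8. F8 would be added at −78 °C to two equivalents of lithiated pyranone 5, the second equivalent serving to deprotonate the more acidic product, which gives 7 directly in a Claisen-type C-acylation.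

Step 8.
- What may go wrong: once boron is bound to the C2 phenoxide and the ketone oxygen, a methoxyl ortho to the ketone (C6 or C2') may lose its methyl group by chelation-assisted cleavage, or the benzyl ether may be cleaved incompletely at low temperature.
- Fallback: the benzyl group is removed before chlorine is present; the sequence sets out from 10 and returns at 12. Hydrogenolysis of 10 (H2, Pd/C, EtOAc) would give (2-hydroxy-4,6-dimethoxyphenyl)(4-hydroxy-2-methoxy-6-methylphenyl)methanone F9. Acetic anhydride and pyridine at 0 °C should acylate only the non-chelated 4'-hydroxyl to give 4-(2-hydroxy-4,6-dimethoxybenzoyl)-3-methoxy-5-methylphenyl acetate F10, in which ring B is also deactivated toward electrophiles. Chlorination as in step 7 would give 4-(3-chloro-2-hydroxy-4,6-dimethoxybenzoyl)-3-methoxy-5-methylphenyl acetate F11, and K2CO3 in methanol would remove the acetate to give 12.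

**Further compounds**

F1 | step 5 | 1,3-dimethoxy-5-(methoxymethoxy)benzene | COCOc1cc(OC)cc(OC)c1
F2 | step 5 | [4-(benzyloxy)-2-methoxy-6-methylphenyl][2,4-dimethoxy-6-(methoxymethoxy)phenyl]methanol (racemic) | COCOc1cc(OC)cc(OC)c1C(O)c1c(C)cc(OCc2ccccc2)cc1OC
F3 | step 5 | [4-(benzyloxy)-2-methoxy-6-methylphenyl][2,4-dimethoxy-6-(methoxymethoxy)phenyl]methanone | COCOc1cc(OC)cc(OC)c1C(=O)c1c(C)cc(OCc2ccccc2)cc1OC
F4 | step 7 | 2-chloro-1,5-dimethoxy-3-(methoxymethoxy)benzene | COCOc1cc(OC)cc(OC)c1Cl
F5 | step 7 | [4-(benzyloxy)-2-methoxy-6-methylphenyl][3-chloro-4,6-dimethoxy-2-(methoxymethoxy)phenyl]methanol (racemic) | COCOc1c(Cl)c(OC)cc(OC)c1C(O)c1c(C)cc(OCc2ccccc2)cc1OC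
F6 | step 7 | [4-(benzyloxy)-2-methoxy-6-methylphenyl][3-chloro-4,6-dimethoxy-2-(methoxymethoxy)phenyl]methanone | COCOc1c(Cl)c(OC)cc(OC)c1C(=O)c1c(C)cc(OCc2ccccc2)cc1OC
F7 | step 3 | 4-(benzyloxy)-2-methoxy-6-methylbenzoic acid | COc1cc(OCc2ccccc2)cc(C)c1C(=O)O
F8 | step 3 | 4-(benzyloxy)-2-methoxy-6-methylbenzoyl chloride | COc1cc(OCc2ccccc2)cc(C)c1C(Cl)=O
F9 | step 8 | (2-hydroxy-4,6-dimethoxyphenyl)(4-hydroxy-2-methoxy-6-methylphenyl)methanone | COc1cc(O)c(C(=O)c2c(C)cc(O)cc2OC)c(OC)c1
F10 | step 8 | 4-(2-hydroxy-4,6-dimethoxybenzoyl)-3-methoxy-5-methylphenyl acetate | COc1cc(O)c(C(=O)c2c(C)cc(OC(C)=O)cc2OC)c(OC)c1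
F11 | step 8 | 4-(3-chloro-2-hydroxy-4,6-dimethoxybenzoyl)-3-methoxy-5-methylphenyl acetate | COc1cc(OC)c(C(=O)c2c(C)cc(OC(C)=O)cc2OC)c(O)c1Cl
A1 | alternative 1 | 1-[3-chloro-4,6-dimethoxy-2-(methoxymethoxy)phenyl]but-2-yn-1-one | CC#CC(=O)c1c(OC)cc(OC)c(Cl)c1OCOC
A2 | alternative 1 | 1,1-dimethoxy-3-(trimethylsilyloxy)buta-1,3-diene | COC(OC)=CC(=C)O[Si](C)(C)C
A3 | alternative 1 | [3-chloro-4,6-dimethoxy-2-(methoxymethoxy)phenyl](4-hydroxy-2-methoxy-6-methylphenyl)methanone | COCOc1c(Cl)c(OC)cc(OC)c1C(=O)c1c(C)cc(O)cc1OC
A4 | alternative 2 | 2-chloro-4-iodo-1,5-dimethoxy-3-(methoxymethoxy)benzene | COCOc1c(Cl)c(OC)cc(OC)c1I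
A5 | alternative 2 | carbon monoxide | [C-]#[O+]
A6 | alternative 2 | [2-methoxy-4-(methoxymethoxy)-6-methylphenyl]boronic acid | COCOc1cc(C)c(B(O)O)c(OC)c1
A7 | alternative 2 | [3-chloro-4,6-dimethoxy-2-(methoxymethoxy)phenyl][2-methoxy-4-(methoxymethoxy)-6-methylphenyl]methanone | COCOc1c(Cl)c(OC)cc(OC)c1C(=O)c1c(C)cc(OCOC)cc1OC
A8 | alternative 3 | 5-(benzyloxy)-3-methoxy-2-(trimethylsilyl)phenyl trifluoromethanesulfonate | COc1cc(OCc2ccccc2)cc(OS(=O)(=O)C(F)(F)F)c1[Si](C)(C)C
A9 | alternative 3 | methyl 3-[2-(benzyloxy)-3-chloro-4,6-dimethoxyphenyl]-3-oxopropanoate | COC(=O)CC(=O)c1c(OC)cc(OC)c(Cl)c1OCc1ccccc1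
A10 | alternative 3 | methyl 2-{5-(benzyloxy)-2-[2-(benzyloxy)-3-chloro-4,6-dimethoxybenzoyl]-3-methoxyphenyl}acetate | COC(=O)Cc1cc(OCc2ccccc2)cc(OC)c1C(=O)c1c(OCc2ccccc2)c(Cl)c(OC)cc1OC
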